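**One step.** In a one-step world you wait 5 half-lives, call the flask finished, and read the yield. Here is the problem:

| flask | substrate | temperature | remark | time |
|---|---|---|---|---|
| grey | 0.50 M | 0 °C | run made earlier |  |
| birch | 0.25 M | 0 °C |  | 6.0 h |
| oak | 0.25 M | −15 °C |  | 6.0 h |

grey run (percent of the substrate charged)

| time / min | target / % | substrate / % |
|---|---|---|
| 20.0 | 36 | 35 |
| 40.0 | 49 | 16 |
| 60.0 | 53 | 6 |
| 80.0 | 55 | 0 |
| 120 | 55 | 3 |

(readings scatter by 1.5 percentage points)

1. the best flask by amount of target, in percent of the substrate charged; "all alike" if 1.5 percentage points covers them all (birch / oak / all alike)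
2. amount of target at the end, in percent of the substrate charged, birch
3. amount of target at the end, in percent of the substrate charged, oak

- what was read earlier has a scatter of 1.5 percentage points, one standard deviation
- the earlier runs do not show what temperature does; that part of a forecast is a guess

**The count.** The grey run's substrate falls to 16% by 40.0 min, which gives 15.1 min as the half-life, the time in which whatever substrate is left halves. That is my reading from one point; the forecast, using three, has about 14 min. The substrate readings roughly fit one such time, so I expect halving the charge to 0.25 M to leave it alone. Birch then gets 23.8 half-lives, far past the rule's 5, so I expect it on grey's plateau of 55%.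

**The border.** Oak gets the same 6.0 h at −15 °C, and no earlier run shows how far that stretches the half-life. The ratio of the time to 5 half-lives gives the border: 4.76. If the cold stretches the half-life by more than that, the rule stops working for oak, and its yield depends on substrate still unreacted.

**The forecast.** It names birch, with 55% (50% to 60%) for birch and 51% (38% to 63%) for oak. Its words: “incomplete conversion tips the choice to birch”.

**The result.** Oak gives 57.3% and birch 53.6%, so the best flask is oak.

    substrate → intermediate A (k = 1.78 × 10⁻⁵ s⁻¹, Ea = 90.0 kJ mol⁻¹)
    target → over-reaction product (k = 1.97 × 10⁻⁶ s⁻¹, Ea = 101 kJ mol⁻¹)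
    intermediate B → side product B (k = 7.33 × 10⁻⁵ s⁻¹, Ea = 83.0 kJ mol⁻¹)
    intermediate A → side product A (k = 6.73 × 10⁻⁵ s⁻¹, Ea = 85.0 kJ mol⁻¹)
    substrate → target (k = 4.78 × 10⁻⁴ s⁻¹, Ea = 78.0 kJ mol⁻¹)
    substrate → intermediate B (k = 3.61 × 10⁻⁴ s⁻¹, Ea = 93.0 kJ mol⁻¹)
    (constants at 0 °C)

**Border crossed.** At 6.00 h oak still holds 11% of its substrate, which is 3.12 half-lives, short of 5. So oak's half-life reads about 7.62 times grey's 15.1 min, past the border. The step from substrate to intermediate B costs birch 39 percentage points of target and oak less, 17 points. Oak still wins, partly because cold slows that step: with that temperature effect taken away, birch minus oak moves from −3.7 points to 30 points. The selectivity factor, target step over intermediate B step, starts at 1.9 in oak. The stretched half-life puts the substrate of an oak flask stopped at 4.0 h at 23.6%, and that flask holds 23.6%.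

All runs stem from a simulated flask for substances that don't exist; noise was put on by code.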